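**How much coupling partner stands in the ochre flask against what could use it?**

Counted as fractions of the two substrates together, each substrate is 0.5 of the charge. The 1.10 equiv is reckoned on the left-handed substrate, which makes the coupling partner 55.0 %.

all flasks: left-handed substrate 0.25 M; right-handed substrate 0.25 M
- ochre: coupling partner 1.1 equiv; free catalyst 13 mol%; the very flask that is asked about, followed so far
- teal: coupling partner 1.1 equiv; free catalyst 6.5 mol%; run made earlier
- flask: coupling partner 1.10 equiv; free catalyst 13 mol%

| ochre: time / h | ochre: left-handed product / % | teal: time / d | teal: left-handed product / % |
|---|---|---|---|
| 4.00 | 6 | 0.833 | 12 |
| 10.0 | 8 | 1.67 | 15 |
| 20.0 | 15 | 4.00 | 25 |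
| 30.0 | 22 | 10.0 | 25 |

(each reading ± 2 percentage points)

- free catalyst is single-handed; left-handed substrate and right-handed substrate are mirror images of each other, charged as a racemate, each of them at the stated concentration
- the analysis behind the earlier runs scatters by 2 percentage points, standard deviation
- no earlier run changes the charge of coupling partner; that part of a forecast is a guess

- apparent order in free catalyst when 20 % of the left-handed substrate and right-handed substrate together are converted (percent change of the rate of making left-handed product for one percent more free catalyst charged)
- apparent order in coupling partner when 20 % of the left-handed substrate and right-handed substrate together are converted (percent change of the rate of making left-handed product for one percent more coupling partner charged)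

**What do the runs say about free catalyst?**

I replace each curve by its mean rate up to the same reading. Left-handed product reaches 15 % in ochre after 20.0 h, and 15 % in teal after 40.08 h, with half the catalyst. The mean rates differ by a factor 2.00 for a loading ratio of 2.00, so my order is 1.00.

**Where is that weak?**

A mean is not the rate at the mark, and each reading scatters by 2 percentage points. Teal also reads 25 % after 4.00 d and 25 % after 10.0 d, so by these readings its rate fades. If the fade is loss of catalyst, the flask with more catalyst reaches the mark sooner with more of it intact, and the local order lies above my figure.

**And the coupling partner, which no run varies?**

Then I reason from amounts. The order compares flasks at the same conversion. If each converted substrate takes one coupling partner, whichever its hand, then 35.0 % remains at 20 %. Extra charge stays wholly in that remainder, so one percent more charge raises it by 1.57 percent. That ratio of charge to remainder at the mark I call the lever.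

**Its weak spot?**

It assumes a rate first order in coupling partner; for another order, the lever multiplies that order. I commit to 1.57.

The forecast differs from my figures, with 1.2 for free catalyst and 0.5 for coupling partner: “No run varies the coupling partner, so its order is a guess”.

The simulation of the ochre flask gives 1.2 for free catalyst and 1.8 for coupling partner.

    coupling partner + free catalyst + left-handed substrate → free catalyst + left-handed product (k = 3.15 L² mol⁻² h⁻¹)
    coupling partner + free catalyst + right-handed substrate → free catalyst + right-handed product (k = 1.02 L² mol⁻² h⁻¹)
    free catalyst → spent catalyst (k = 0.0112 h⁻¹)

The lever of 1.57 stands below the 1.8 of the ochre flask, where 82.6 % of the catalyst is free at the mark. After 10.0 d the ochre flask holds 17.6 % of its coupling partner and 6.80 % free catalyst, and the left-handed step then gives the coupling partner a half-life of 45 d, far longer than the half-life of 2.58 d of free catalyst against its loss to spent catalyst. After 100 d the ochre flask has 0 % free catalyst, with 16.1 % of the coupling partner still there.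

All runs come from a simulation with made-up constants; noise was put on by code.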